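**Assumption:** atom labels C1–C15 follow germacranolide numbering (lactone C12 on O6, C14 = ester carbon on C10, side chain on O8). Nothing beyond the given SMILES is assumed. The route is a paper design; no step has been run.

## Retrosynthetic overview

1. 26 ⇐ 24: CrCl2 Barbier allylation (C6–C7) of a 3-(bromomethyl)-5,6-dihydropyran-2-one onto the tethered (Z)-enal; the new O6 alkoxide then takes the acyl group from O9. Ten-membered carbocycle and γ-lactone form in one operation and 9-OH is set free.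
2. 24 ⇐ 22 + 10: C1=C10 by cross-metathesis of the vinyl oxirane with the 2-substituted acrylate, then oxidation at C6.
3. 22 ⇐ 14 + 16 + 4: δ-lactone by RCM (masks O9, fixes the allyl geometry); C8/C9 syn-diol by alkoxyallylboration of 2-bromoacrolein; C14 by carbonylation; side chain by Sharpless epoxidation.
4. 10 ⇐ 5 + 7: cis-vinyl oxirane (C2, C3) by chloroallylboration of the lactol of 3-methylfuran-2(5H)-one.
5. Ring order: side-chain oxirane (step 2), ring oxirane (step 5), temporary δ-lactone (step 9), then carbocycle and γ-lactone together (step 14, δ-lactone opens).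

## Route

**Step 1**
Reactants: 1 methyl angelate [methyl (2Z)-2-methylbut-2-enoate]
Product: 2 (2Z)-2-methylbut-2-en-1-ol
Conditions: i-Bu2AlH (2.2 equiv), CH2Cl2, −78 → 0 °C; aq. KNaC4H4O6
Reagents that add atoms: none
Why: 1,2-reduction of the ester by the aluminium hydride (ester reduction) leaves the Z-trisubstituted alkene untouched.

**Step 2**
Reactants: 2 (2Z)-2-methylbut-2-en-1-ol
Product: 3 [(2R,3S)-2,3-dimethyloxiran-2-yl]methanol
Conditions: Ti(OiPr)4 (10 mol%), D-(−)-diethyl tartrate (12 mol%), t-BuOOH, 4 Å MS, CH2Cl2, −20 °C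
Reagents that add atoms: tert-butyl hydroperoxide, CC(C)(C)OO
Why: Sharpless asymmetric epoxidation; the D-(−)-tartrate catalyst delivers oxygen to the alkene face that gives (2R,3S), and the Z-alkene fixes the cis relation of C3-methyl and CH2OH.

**Step 3**
Reactants: 3 [(2R,3S)-2,3-dimethyloxiran-2-yl]methanol
Product: 4 (2S,3S)-2,3-dimethyloxirane-2-carboxylic acid
Conditions: TEMPO (20 mol%), PhI(OAc)2 (2.2 equiv), MeCN/H2O 1:1, rt
Reagents that add atoms: water, O
Why: TEMPO/oxoammonium oxidation through the aldehyde hydrate gives the acid without touching the epoxide; the descriptor at C2 changes only because of CIP priorities.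

**Step 4**
Reactants: 5 3-methylfuran-2(5H)-one
Product: 6 3-methyl-2,5-dihydrofuran-2-ol
Conditions: i-Bu2AlH (1.05 equiv), CH2Cl2, −78 °C; aq. KNaC4H4O6
Reagents that add atoms: none
Why: partial hydride reduction of the butenolide stops at the lactol, the ring-locked form of (2Z)-4-hydroxy-2-methylbut-2-enal, so the C4=C5 geometry is secured by the ring.

**Step 5**
Reactants: 6 3-methyl-2,5-dihydrofuran-2-ol; 7 allyl chloride
Product: 10 (2Z)-3-[(2S,3R)-3-ethenyloxiran-2-yl]but-2-en-1-ol, via chloroallylborane 8 (not isolated), via syn-chlorohydrin 9 (not isolated)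
Conditions: 7, (+)-Ipc2BOMe, LiN(c-C6H11)2, Et2O, −95 °C; BF3·OEt2; 6, −95 → −78 °C; NaOH, H2O2, H2O, 0 °C → rt
Reagents that add atoms: none
Why: Oehlschlager–Brown (Z)-γ-chloroallylboration of the open-chain aldehyde through a chair transition state gives the syn-chlorohydrin, with the isopinocampheyl groups directing attack to the Re face (C3 = S), and hydroxide then closes the ring with inversion at C2 to the cis-epoxide (C2 = R).

**Step 6**
Reactants: 11 2-bromoprop-2-enal; 12 3-(methoxymethoxy)prop-1-ene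
Product: 14 (3R,4S)-2-bromo-4-(methoxymethoxy)hexa-1,5-dien-3-ol, via alkoxyallylborane 13 (not isolated)
Conditions: 12, s-BuLi, THF, −78 °C; (+)-Ipc2BOMe; BF3·OEt2; 11, −78 °C; NaOH, H2O2
Reagents that add atoms: none
Why: Brown (Z)-γ-alkoxyallylboration; the chair transition state of the Z-reagent gives the syn C8/C9 relation and the isopinocampheyl groups direct Re-face attack, setting C9 (3R here) and C8 (4S).

**Step 7**
Reactants: 14 (3R,4S)-2-bromo-4-(methoxymethoxy)hexa-1,5-dien-3-ol
Product: 15 methyl (3S,4S)-3-hydroxy-4-(methoxymethoxy)-2-methylidenehex-5-enoate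
Conditions: Pd(PPh3)4 (5 mol%), CO (1 atm), Et3N, MeOH, 60 °C
Reagents that add atoms: carbon monoxide, [C-]#[O+]; methanol, CO
Why: palladium-catalysed methoxycarbonylation of the vinyl bromide (oxidative addition, CO insertion, methanolysis) installs C14 before any allylic ester or vinyl oxirane is present; no stereocentre is touched.

**Step 8**
Reactants: 15 methyl (3S,4S)-3-hydroxy-4-(methoxymethoxy)-2-methylidenehex-5-enoate; 16 2-(bromomethyl)prop-2-enoic acid
Product: 18 methyl (3S,4S)-3-{[2-(bromomethyl)prop-2-enoyl]oxy}-4-(methoxymethoxy)-2-methylidenehex-5-enoate, via acid chloride 17 (not isolated)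
Conditions: 16, Me2C=C(Cl)NMe2, CH2Cl2, 0 °C; then 15, 2,6-lutidine, −20 °C → rt
Reagents that add atoms: none
Why: esterification through the acid chloride made under neutral conditions; the hindered, non-nucleophilic base avoids SN2′ attack on the bromomethyl acrylate that DMAP-type catalysts would cause.

**Step 9**
Reactants: 18 methyl (3S,4S)-3-{[2-(bromomethyl)prop-2-enoyl]oxy}-4-(methoxymethoxy)-2-methylidenehex-5-enoate
Product: 19 methyl 2-[(2S,3S)-5-(bromomethyl)-3-(methoxymethoxy)-6-oxo-3,6-dihydro-2H-pyran-2-yl]prop-2-enoate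
Conditions: second-generation Hoveyda–Grubbs catalyst RuCl2(H2IMes)(=CH-C6H4-2-OiPr) (5 mol%), CH2Cl2 (5 mM), 40 °C
Reagents that add atoms: none
Why: ring-closing metathesis; the carbene forms at the only monosubstituted alkene and closes onto the 2-(bromomethyl)acrylate to the six-membered lactone, while the other 1,1-disubstituted acrylate could only give a cyclobutene and stays.

**Step 10**
Reactants: 19 methyl 2-[(2S,3S)-5-(bromomethyl)-3-(methoxymethoxy)-6-oxo-3,6-dihydro-2H-pyran-2-yl]prop-2-enoate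
Product: 20 methyl 2-[(2S,3S)-5-(bromomethyl)-3-hydroxy-6-oxo-3,6-dihydro-2H-pyran-2-yl]prop-2-enoate
Conditions: CF3CO2H/CH2Cl2 1:4 (wet), 0 °C → rt
Reagents that add atoms: none
Why: acid hydrolysis of the methoxymethyl acetal, done before any epoxide is in the molecule; the freed 8-OH is trans to CH2Br across the ring alkene and cannot cyclise onto it.

**Step 11**
Reactants: 20 methyl 2-[(2S,3S)-5-(bromomethyl)-3-hydroxy-6-oxo-3,6-dihydro-2H-pyran-2-yl]prop-2-enoate; 4 (2S,3S)-2,3-dimethyloxirane-2-carboxylic acid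
Product: 22 (2S,3S)-5-(bromomethyl)-2-(3-methoxy-3-oxoprop-1-en-2-yl)-6-oxo-3,6-dihydro-2H-pyran-3-yl (2S,3S)-2,3-dimethyloxirane-2-carboxylate, via epoxyangeloyl chloride 21 (not isolated)
Conditions: 4, Me2C=C(Cl)NMe2, CH2Cl2, 0 °C; then 20, 2,6-lutidine, 0 °C → rt
Reagents that add atoms: none
Why: esterification through the acid chloride; the acid has no α-hydrogen so it cannot epimerise, and O9 is already tied up in the lactone so only O8 is acylated.

**Step 12**
Reactants: 22 (the epoxyangelate lactone); 10 (2Z)-3-[(2S,3R)-3-ethenyloxiran-2-yl]but-2-en-1-ol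
Product: 23 (2S,3S)-5-(bromomethyl)-2-[(1E)-1-{(2R,3S)-3-[(2Z)-4-hydroxybut-2-en-2-yl]oxiran-2-yl}-3-methoxy-3-oxoprop-1-en-2-yl]-6-oxo-3,6-dihydro-2H-pyran-3-yl (2S,3S)-2,3-dimethyloxirane-2-carboxylate
Conditions: second-generation Hoveyda–Grubbs catalyst RuCl2(H2IMes)(=CH-C6H4-2-OiPr) (10 mol%), 10 (2 equiv, in portions), CH2Cl2, 40 °C
Reagents that add atoms: none
Why: olefin cross-metathesis between a monosubstituted alkene and a 2-substituted acrylate that cannot homodimerise, as with methacrylates; the trisubstituted enoate forms under thermodynamic control with C2 trans to CO2Me (E), the geometry of the target.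

**Step 13**
Reactants: 23 (the seco-alcohol)
Product: 24 (2S,3S)-5-(bromomethyl)-2-[(1E)-3-methoxy-3-oxo-1-{(2R,3S)-3-[(2Z)-4-oxobut-2-en-2-yl]oxiran-2-yl}prop-1-en-2-yl]-6-oxo-3,6-dihydro-2H-pyran-3-yl (2S,3S)-2,3-dimethyloxirane-2-carboxylate
Conditions: TEMPO (10 mol%), PhI(OAc)2 (1.2 equiv), CH2Cl2, rt
Reagents that add atoms: none
Why: oxoammonium (TEMPO) oxidation of the only free alcohol gives the (Z)-enal under neutral conditions without Z/E isomerisation or epoxide opening.

**Step 14**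
Reactants: 24 (the seco-aldehyde)
Product: 26 methyl (1(10)E,2R,3S,4Z,6R,7S,8S,9S)-8-{[(2S,3S)-2,3-dimethyloxirane-2-carbonyl]oxy}-2,3-epoxy-9-hydroxygermacra-1(10),4,11(13)-trien-12,6-olid-14-oate (CNP0291485.3), via bridged delta-lactone 25 (not isolated)
Conditions: CrCl2 (6 equiv), DMF/THF 1:1, 2 mM, slow addition of 24, rt; aq. NH4Cl
Reagents that add atoms: none
Why: Proposed new method: divalent chromium turns the cyclic allylic bromide into an allylchromium that adds through C7 to the tethered aldehyde in a chair transition state; the ring-fixed E-type allyl geometry gives the anti (6,7-trans) adduct, attack comes anti to the 8-acyloxy group, and the O6 chromium alkoxide then opens the strained bridging δ-lactone by 5-exo acyl transfer to give the fused γ-lactone and free 9-OH, so carbocycle and lactone form in one flask. The closest known reactions are chromium-mediated Barbier macrocyclisation/lactonisation of 2-(bromomethyl)acrylates in germacranolide synthesis and Barbier allylations with 3-(bromomethyl)butenolides.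

## Compound list

1 | methyl angelate, methyl (2Z)-2-methylbut-2-enoate | C/C=C(/C)C(=O)OC | starting material
2 | (2Z)-2-methylbut-2-en-1-ol | C/C=C(/C)CO | intermediate
3 | [(2R,3S)-2,3-dimethyloxiran-2-yl]methanol | OC[C@@]1(C)O[C@H]1C | intermediate
4 | (2S,3S)-2,3-dimethyloxirane-2-carboxylic acid | OC(=O)[C@@]1(C)O[C@H]1C | intermediate
5 | 3-methylfuran-2(5H)-one | CC1=CCOC1=O | starting material
6 | 3-methyl-2,5-dihydrofuran-2-ol (racemic lactol) | CC1=CCOC1O | intermediate
7 | allyl chloride, 3-chloroprop-1-ene | C=CCCl | starting material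
8 | [(2Z)-3-chloroprop-2-en-1-yl]diisopinocampheylborane (from (+)-Ipc2BOMe) | Cl/C=C\CB([C@H]1C[C@H]2C[C@@H]([C@@H]1C)C2(C)C)[C@H]1C[C@H]2C[C@@H]([C@@H]1C)C2(C)C | intermediate
9 | (2Z,4S,5S)-5-chloro-3-methylhepta-2,6-diene-1,4-diol | OC/C=C(/C)[C@H](O)[C@@H](Cl)C=C | intermediate
10 | (2Z)-3-[(2S,3R)-3-ethenyloxiran-2-yl]but-2-en-1-ol | OC/C=C(/C)[C@@H]1O[C@@H]1C=C | intermediate
11 | 2-bromoprop-2-enal (2-bromoacrolein) | C=C(Br)C=O | starting material
12 | 3-(methoxymethoxy)prop-1-ene (allyl methoxymethyl ether) | C=CCOCOC | starting material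
13 | [(2Z)-3-(methoxymethoxy)prop-2-en-1-yl]diisopinocampheylborane (from (+)-Ipc2BOMe) | COCO/C=C\CB([C@H]1C[C@H]2C[C@@H]([C@@H]1C)C2(C)C)[C@H]1C[C@H]2C[C@@H]([C@@H]1C)C2(C)C | intermediate
14 | (3R,4S)-2-bromo-4-(methoxymethoxy)hexa-1,5-dien-3-ol | C=C(Br)[C@H](O)[C@@H](OCOC)C=C | intermediate
15 | methyl (3S,4S)-3-hydroxy-4-(methoxymethoxy)-2-methylidenehex-5-enoate | C=C(C(=O)OC)[C@H](O)[C@@H](OCOC)C=C | intermediate
16 | 2-(bromomethyl)prop-2-enoic acid | C=C(CBr)C(=O)O | starting material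
17 | 2-(bromomethyl)prop-2-enoyl chloride | C=C(CBr)C(Cl)=O | intermediate
18 | methyl (3S,4S)-3-{[2-(bromomethyl)prop-2-enoyl]oxy}-4-(methoxymethoxy)-2-methylidenehex-5-enoate | C=C(C(=O)OC)[C@H](OC(=O)C(=C)CBr)[C@@H](OCOC)C=C | intermediate
19 | methyl 2-[(2S,3S)-5-(bromomethyl)-3-(methoxymethoxy)-6-oxo-3,6-dihydro-2H-pyran-2-yl]prop-2-enoate | C=C(C(=O)OC)[C@@H]1OC(=O)C(CBr)=C[C@@H]1OCOC | intermediate
20 | methyl 2-[(2S,3S)-5-(bromomethyl)-3-hydroxy-6-oxo-3,6-dihydro-2H-pyran-2-yl]prop-2-enoate | C=C(C(=O)OC)[C@@H]1OC(=O)C(CBr)=C[C@@H]1O | intermediate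
21 | (2S,3S)-2,3-dimethyloxirane-2-carbonyl chloride | ClC(=O)[C@@]1(C)O[C@H]1C | intermediate
22 | (2S,3S)-5-(bromomethyl)-2-(3-methoxy-3-oxoprop-1-en-2-yl)-6-oxo-3,6-dihydro-2H-pyran-3-yl (2S,3S)-2,3-dimethyloxirane-2-carboxylate | C=C(C(=O)OC)[C@@H]1OC(=O)C(CBr)=C[C@@H]1OC(=O)[C@@]2(C)O[C@H]2C | intermediate
23 | seco-alcohol: 22 with the acrylate =CH2 replaced by (E)-=CH–[(2R,3S)-3-((2Z)-4-hydroxybut-2-en-2-yl)oxiran-2-yl] | OC/C=C(/C)[C@@H]1O[C@@H]1/C=C(/C(=O)OC)[C@@H]2OC(=O)C(CBr)=C[C@@H]2OC(=O)[C@@]3(C)O[C@H]3C | intermediate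
24 | seco-aldehyde: the (2Z)-4-oxobut-2-en-2-yl analogue of 23 | O=C/C=C(/C)[C@@H]1O[C@@H]1/C=C(/C(=O)OC)[C@@H]2OC(=O)C(CBr)=C[C@@H]2OC(=O)[C@@]3(C)O[C@H]3C | intermediate
25 | bridged δ-lactone (C12–O9 lactone across C7/C9 of the ten-membered ring, C11=C13 exo-methylene, 6-OH formed as its chromium alkoxide; 2R,3S,6R,7S,8S,9S) | C=C1C(=O)O[C@@H]2[C@@H](OC(=O)[C@@]3(C)O[C@H]3C)[C@@H]1[C@H](O)/C=C(/C)[C@@H]4O[C@@H]4/C=C2/C(=O)OC | intermediate
26 | CNP0291485.3, methyl (1(10)E,2R,3S,4Z,6R,7S,8S,9S)-8-{[(2S,3S)-2,3-dimethyloxirane-2-carbonyl]oxy}-2,3-epoxy-9-hydroxygermacra-1(10),4,11(13)-trien-12,6-olid-14-oate | C=C1C(=O)O[C@@H]2/C=C(/C)[C@@H]3O[C@@H]3/C=C(/C(=O)OC)[C@H](O)[C@@H](OC(=O)[C@@]3(C)O[C@H]3C)[C@@H]12 | target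

## Step count and risks

Total step count: 14 (side chain 3, vinyl oxirane 2, lactone fragment 6, union and end game 3).
Longest linear sequence: 9 steps (steps 6–14, from 11 and 12 to 26).

**Steps most likely to fail**

1. **Step 14 (ring closure).** The aldehyde has to reach the C7 face anti to the 8-acyloxy group while tethered through C9, so the δ-lactone bridge in 25 is trans-1,3 and strained. Oligomerisation, the C7 epimer, furan formation from the (Z)-epoxy-enal under Lewis-acidic trivalent chromium, or O8→O9 acyl migration in the alkoxide can compete.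
 Fallback: this sets out from 10 and 22 and comes back at 26. Alcohol 10 is oxidised with TEMPO/PhI(OAc)2 to the epoxy-enal (2Z)-3-[(2S,3R)-3-ethenyloxiran-2-yl]but-2-enal F1. F1 and bromide 22 are joined by an intermolecular CrCl2 Barbier reaction, where attack anti to the acyloxy group is unconstrained, and acyl transfer in the flask gives the open-chain trans-lactone methyl (3S,4S)-4-{[(2S,3S)-2,3-dimethyloxirane-2-carbonyl]oxy}-4-[(2R,3S)-2-{(1Z)-2-[(2S,3R)-3-ethenyloxiran-2-yl]prop-1-en-1-yl}-4-methylidene-5-oxooxolan-3-yl]-3-hydroxy-2-methylidenebutanoate F2. Ring-closing metathesis of F2 (second-generation Hoveyda–Grubbs catalyst, high dilution) then forms C1=C10 and gives 26.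

2. **Step 12 (cross-metathesis).** The acrylate is 1,1-disubstituted and branched at the allylic carbon, and the vinyl oxirane homodimerises; conversion may be low, and 23 is a cis-divinyl oxirane that should not be heated above about 40 °C.
 Fallback: this sets out from 20 and 10 and comes back at 24. The two alcohols are tied together with iPr2SiCl2/2,6-lutidine as the mixed silyl diether F3. The metathesis is then run as a ring closure inside the twelve-membered siloxane to give the macrocyclic siloxane F4. Buffered HF·pyridine removes the tether to give the diol F5, TEMPO/PhI(OAc)2 oxidises only the primary allylic alcohol to the hydroxy-enal F6, and acylation of the 8-OH with acid chloride 21 gives 24.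

3. **Step 5 (chloroallylboration of the lactol).** The lactol has to open at −95 °C, where the chloroallylborane is still stable, and the free 6-OH of 10 can open the oxirane on basic work-up.
 Fallback: this sets out from 5 and comes back at 10. LiAlH4 reduction gives (2Z)-2-methylbut-2-ene-1,4-diol F7. Silylation of the less hindered hydroxyl with t-BuMe2SiCl gives the mono-silyl ether F8, and Dess–Martin oxidation gives the true aldehyde (2Z)-4-{[tert-butyl(dimethyl)silyl]oxy}-2-methylbut-2-enal F9. The same chloroallylboration with 7 and NaOH/H2O2 work-up gives the silyl-protected vinyl oxirane F10, and Bu4NF then gives 10.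

## Further compounds

F1 | step 14 | (2Z)-3-[(2S,3R)-3-ethenyloxiran-2-yl]but-2-enal | O=C/C=C(/C)[C@@H]1O[C@@H]1C=C
F2 | step 14 | methyl (3S,4S)-4-{[(2S,3S)-2,3-dimethyloxirane-2-carbonyl]oxy}-4-[(2R,3S)-2-{(1Z)-2-[(2S,3R)-3-ethenyloxiran-2-yl]prop-1-en-1-yl}-4-methylidene-5-oxooxolan-3-yl]-3-hydroxy-2-methylidenebutanoate | C=C1C(=O)O[C@H](/C=C(/C)[C@@H]2O[C@@H]2C=C)[C@H]1[C@H](OC(=O)[C@@]3(C)O[C@H]3C)[C@@H](O)C(=C)C(=O)OC
F3 | step 12 | mixed diisopropylsilyl diether of 20 (through O8) and 10 (through O6) | C=C(C(=O)OC)[C@@H]1OC(=O)C(CBr)=C[C@@H]1O[Si](C(C)C)(C(C)C)OC/C=C(/C)[C@@H]2O[C@@H]2C=C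
F4 | step 12 | twelve-membered siloxane from ring-closing metathesis of F3 (C1=C10 E, C4=C5 Z) | COC(=O)/C1=C/[C@H]2O[C@H]2/C(C)=C\CO[Si](C(C)C)(C(C)C)O[C@H]2C=C(CBr)C(=O)O[C@@H]12
F5 | step 12 | diol: 23 without the epoxyangeloyl group (8-OH and 6-OH free) | OC/C=C(/C)[C@@H]1O[C@@H]1/C=C(/C(=O)OC)[C@@H]2OC(=O)C(CBr)=C[C@@H]2O
F6 | step 12 | hydroxy-enal: 24 without the epoxyangeloyl group (8-OH free) | O=C/C=C(/C)[C@@H]1O[C@@H]1/C=C(/C(=O)OC)[C@@H]2OC(=O)C(CBr)=C[C@@H]2O
F7 | step 5 | (2Z)-2-methylbut-2-ene-1,4-diol | OC/C=C(/C)CO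
F8 | step 5 | (2Z)-4-{[tert-butyl(dimethyl)silyl]oxy}-2-methylbut-2-en-1-ol | CC(C)(C)[Si](C)(C)OC/C=C(/C)CO
F9 | step 5 | (2Z)-4-{[tert-butyl(dimethyl)silyl]oxy}-2-methylbut-2-enal | CC(C)(C)[Si](C)(C)OC/C=C(/C)C=O
F10 | step 5 | tert-butyl{[(2Z)-3-[(2S,3R)-3-ethenyloxiran-2-yl]but-2-en-1-yl]oxy}dimethylsilane | CC(C)(C)[Si](C)(C)OC/C=C(/C)[C@@H]1O[C@@H]1C=C
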